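**Retrosynthetic overview** (germacrane numbering: C6 lactone carbinol, C8 angelate carbinol, C2 free carbinol, C14 CH2OH)
1. Avoided: the usual Cr/Zn allylation macrocyclisation at C6–C7. The ten-membered ring is instead closed last, at C1=C10, by RCM of an unprotected seco-diene (ring-cis trisubstituted olefin).
2. C8–O angelate; C7–C8 by a vinylogous Zn-Barbier reaction of a chiral 3-(bromomethyl)butenolide with a β,γ-unsaturated aldehyde, so the C6 centre alone fixes C7 and C8 and the lactone already sits on C6.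
3. Butenolide from a Z-enal: catalytic asymmetric propiolate alkynylation (C6), then vinylalumination / CH2O trapping / lactonisation.
4. Z-C4=C5 and C2 from a 6-vinyl-4-methyl-5,6-dihydropyran-2-one made by catalytic asymmetric vinylogous aldol–lactonisation (cis olefin locked in the six-ring), opened as a Weinreb amide.
5. Ring order: dihydropyranone (temporary) → butenolide → α-methylene-γ-lactone → ten-membered carbocycle.

Assumption: the ligand antipodes named in steps 2 and 5 are those expected to give the drawn configurations; the mirror-image ligand is used if the sense proves opposite.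

**Step 1**
Reactants: 1 ethyl 3-methylbut-2-enoate
Product: 3 [(1-ethoxy-3-methylbuta-1,3-dien-1-yl)oxy]trimethylsilane, via lithium dienolate 2 (not isolated)
Conditions: LDA, THF, −78 °C; TMSCl, −78 °C → rt; distil
Reagents that add atoms: chlorotrimethylsilane C[Si](C)(C)Cl
Why: Kinetic γ-deprotonation of the senecioate gives the extended lithium dienolate, which is O-silylated (silyl dienolate formation).

**Step 2**
Reactants: 3 [(1-ethoxy-3-methylbuta-1,3-dien-1-yl)oxy]trimethylsilane; 4 acrolein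
Product: 5 (6S)-6-ethenyl-4-methyl-5,6-dihydro-2H-pyran-2-one
Conditions: Cu(OTf)2 (10 mol %), (S)-Tol-BINAP (11 mol %), TBAT (20 mol %), THF, −20 °C → rt; aq. HCl work-up
Reagents that add atoms: none
Why: Catalytic asymmetric vinylogous Mukaiyama aldol in which the chiral copper dienolate attacks one face of acrolein through its γ-carbon (sets C2, S) and the copper aldolate closes onto the ester, locking C4=C5 cis inside the six-membered lactone.

**Step 3**
Reactants: 5 (6S)-6-ethenyl-4-methyl-5,6-dihydro-2H-pyran-2-one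
Product: 7 (2Z,5S)-5-{[tert-butyl(dimethyl)silyl]oxy}-N-methoxy-N,3-dimethylhepta-2,6-dienamide, via hydroxy amide 6 (not isolated)
Conditions: MeNH(OMe)·HCl, Me3Al, CH2Cl2, 0 °C → rt; crude + TBSOTf, 2,6-lutidine, CH2Cl2, −78 °C
Reagents that add atoms: N,O-dimethylhydroxylamine hydrochloride CNOC.Cl; tert-butyldimethylsilyl trifluoromethanesulfonate CC(C)(C)[Si](C)(C)OS(=O)(=O)C(F)(F)F
Why: Weinreb aminolysis opens the lactone without touching the Z-olefin, and immediate silylation of the freed carbinol prevents relactonisation (silyl ether formation).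

**Step 4**
Reactants: 7 (2Z,5S)-5-{[tert-butyl(dimethyl)silyl]oxy}-N-methoxy-N,3-dimethylhepta-2,6-dienamide
Product: 8 (2Z,5S)-5-{[tert-butyl(dimethyl)silyl]oxy}-3-methylhepta-2,6-dienal
Conditions: DIBAL-H, THF, −78 °C; Rochelle salt
Reagents that add atoms: none
Why: DIBAL-H reduction of the Weinreb amide stops at the chelated hemiaminal and releases the Z-enal on cold work-up without olefin isomerisation.

**Step 5**
Reactants: 8 (2Z,5S)-5-{[tert-butyl(dimethyl)silyl]oxy}-3-methylhepta-2,6-dienal; 9 methyl propiolate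
Product: 11 methyl (4R,5Z,8S)-8-{[tert-butyl(dimethyl)silyl]oxy}-4-hydroxy-6-methyldeca-5,9-dien-2-ynoate, via zinc acetylide 10 (not isolated)
Conditions: Me2Zn, (S,S)-ProPhenol (20 mol %), Ph3PO (40 mol %), PhMe, 4 °C
Reagents that add atoms: none
Why: Catalytic asymmetric alkynylation in which the dinuclear zinc–ProPhenol complex delivers the propiolate acetylide to one enantioface of the enal, setting C6 (R) under catalyst control independent of remote C2.

**Step 6**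
Reactants: 11 methyl (4R,5Z,8S)-8-{[tert-butyl(dimethyl)silyl]oxy}-4-hydroxy-6-methyldeca-5,9-dien-2-ynoate; 12 formaldehyde
Product: 15 (5R)-5-[(1Z,4S)-4-{[tert-butyl(dimethyl)silyl]oxy}-2-methylhexa-1,5-dien-1-yl]-3-(hydroxymethyl)furan-2(5H)-one, via vinylalane 13 (not isolated), via dihydroxy ester 14 (not isolated)
Conditions: DIBAL-H (2.6 equiv), HMPA, THF, 0 °C; CH2O (gas from (CH2O)n), 0 °C → rt; aq. citric acid; PPTS, CH2Cl2
Reagents that add atoms: none
Why: Conjugate syn-hydroalumination of the ynoate (vinylalumination) puts Al on C11 and H on C7 cis to it, the vinylalane is trapped by formaldehyde with retention (aldol-type trapping), and the resulting Z-γ-hydroxy ester lactonises to the butenolide with C6 untouched.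

**Step 7**
Reactants: 15 (5R)-5-[(1Z,4S)-4-{[tert-butyl(dimethyl)silyl]oxy}-2-methylhexa-1,5-dien-1-yl]-3-(hydroxymethyl)furan-2(5H)-one
Product: 16 (5R)-3-(bromomethyl)-5-[(1Z,4S)-4-{[tert-butyl(dimethyl)silyl]oxy}-2-methylhexa-1,5-dien-1-yl]furan-2(5H)-one
Conditions: CBr4, PPh3, CH2Cl2, 0 °C
Reagents that add atoms: carbon tetrabromide BrC(Br)(Br)Br
Why: Appel bromination of the primary allylic alcohol under neutral conditions that leave the silyl ether and the epimerisable butenolide C6–H alone.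

**Step 8**
Reactants: 17 2-bromoprop-2-en-1-ol
Product: 18 [(2-bromoprop-2-en-1-yl)oxy](tert-butyl)dimethylsilane
Conditions: TBSCl, imidazole, CH2Cl2, rt
Reagents that add atoms: tert-butyldimethylsilyl chloride CC(C)(C)[Si](C)(C)Cl
Why: Standard silyl ether protection of the primary allylic alcohol.

**Step 9**
Reactants: 18 [(2-bromoprop-2-en-1-yl)oxy](tert-butyl)dimethylsilane; 19 ethylene oxide
Product: 21 3-({[tert-butyl(dimethyl)silyl]oxy}methyl)but-3-en-1-ol, via vinyllithium 20 (not isolated)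
Conditions: t-BuLi (2.1 equiv), Et2O, −78 °C; ethylene oxide, BF3·OEt2, −78 °C
Reagents that add atoms: none
Why: Bromine–lithium exchange gives the 2-lithioallyl ether, which opens the BF3-activated epoxide (epoxide ring opening) to the homoallylic alcohol.

**Step 10**
Reactants: 21 3-({[tert-butyl(dimethyl)silyl]oxy}methyl)but-3-en-1-ol
Product: 22 3-({[tert-butyl(dimethyl)silyl]oxy}methyl)but-3-enal
Conditions: Dess–Martin periodinane, pyridine, CH2Cl2, 0 °C; used crude at once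
Reagents that add atoms: none
Why: Buffered Dess–Martin oxidation gives the β,γ-unsaturated aldehyde without migration of the 1,1-disubstituted olefin into conjugation.

**Step 11**
Reactants: 16 (5R)-3-(bromomethyl)-5-[(1Z,4S)-4-{[tert-butyl(dimethyl)silyl]oxy}-2-methylhexa-1,5-dien-1-yl]furan-2(5H)-one; 22 3-({[tert-butyl(dimethyl)silyl]oxy}methyl)but-3-enal
Product: 24 (4R,5R)-4-[(1S)-3-({[tert-butyl(dimethyl)silyl]oxy}methyl)-1-hydroxybut-3-en-1-yl]-5-[(1Z,4S)-4-{[tert-butyl(dimethyl)silyl]oxy}-2-methylhexa-1,5-dien-1-yl]-3-methylideneoxolan-2-one, via allylzinc bromide 23 (not isolated)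
Conditions: Zn dust, THF/sat. aq. NH4Cl, 0 °C → rt
Reagents that add atoms: none
Why: Barbier allylation through the γ-carbon (C7) of the butenolide-derived allylzinc in a chair Zimmerman–Traxler transition state, where the aldehyde adds anti to the C6 side chain (sets C7, trans-lactone) and the ring-locked E-crotyl-type geometry with the aldehyde chain equatorial gives the anti C7/C8 adduct (sets C8, S), unveiling the exo-methylene.

**Step 12**
Reactants: 24 (4R,5R)-4-[(1S)-3-({[tert-butyl(dimethyl)silyl]oxy}methyl)-1-hydroxybut-3-en-1-yl]-5-[(1Z,4S)-4-{[tert-butyl(dimethyl)silyl]oxy}-2-methylhexa-1,5-dien-1-yl]-3-methylideneoxolan-2-one; 25 angelic acid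
Product: 27 (1S)-3-({[tert-butyl(dimethyl)silyl]oxy}methyl)-1-{(2R,3R)-2-[(1Z,4S)-4-{[tert-butyl(dimethyl)silyl]oxy}-2-methylhexa-1,5-dien-1-yl]-4-methylidene-5-oxooxolan-3-yl}but-3-en-1-yl (2Z)-2-methylbut-2-enoate, via mixed anhydride 26 (not isolated)
Conditions: 25, 2,4,6-Cl3C6H2COCl, Et3N, PhMe, rt; then 24, 75 °C (no DMAP)
Reagents that add atoms: none
Why: Yamaguchi-type mixed-anhydride esterification of the only free hydroxyl, run without DMAP so the angelate does not isomerise to tiglate and acylation outruns 6,12→8,12 translactonisation.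

**Step 13**
Reactants: 27 (1S)-3-({[tert-butyl(dimethyl)silyl]oxy}methyl)-1-{(2R,3R)-2-[(1Z,4S)-4-{[tert-butyl(dimethyl)silyl]oxy}-2-methylhexa-1,5-dien-1-yl]-4-methylidene-5-oxooxolan-3-yl}but-3-en-1-yl (2Z)-2-methylbut-2-enoate
Product: 28 (1S)-1-{(2R,3R)-2-[(1Z,4S)-4-hydroxy-2-methylhexa-1,5-dien-1-yl]-4-methylidene-5-oxooxolan-3-yl}-3-(hydroxymethyl)but-3-en-1-yl (2Z)-2-methylbut-2-enoate
Conditions: HF·pyridine, pyridine, THF, 0 °C → rt
Reagents that add atoms: none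
Why: Buffered fluoride desilylation removes both TBS ethers while the angelate, the α-methylene lactone and all stereocentres are untouched.

**Step 14**
Reactants: 28 (1S)-1-{(2R,3R)-2-[(1Z,4S)-4-hydroxy-2-methylhexa-1,5-dien-1-yl]-4-methylidene-5-oxooxolan-3-yl}-3-(hydroxymethyl)but-3-en-1-yl (2Z)-2-methylbut-2-enoate
Product: 29 (3aR,4S,6E,8S,10Z,11aR)-8-hydroxy-6-(hydroxymethyl)-10-methyl-3-methylidene-2-oxo-2,3,3a,4,5,8,9,11a-octahydrocyclodeca[b]furan-4-yl (2Z)-2-methylbut-2-enoate (CNP0270898.1)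
Conditions: Grubbs II (15 mol %, in portions), 2,6-dichloro-1,4-benzoquinone (30 mol %), PhMe (0.5 mM), 80 °C, Ar sparge
Reagents that add atoms: none
Why: Ring-closing metathesis in which ruthenium loads on the monosubstituted C1 vinyl (assisted by the free allylic OH) and closes onto the 1,1-disubstituted C10 olefin; in a ten-membered ring only the ring-cis trisubstituted alkene (C2 cis to C9) is attainable, and no stereocentre is touched.

**Compound list**
1 | ethyl 3-methylbut-2-enoate | CCOC(=O)C=C(C)C | starting material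
2 | lithium 1-ethoxy-3-methylbuta-1,3-dien-1-olate | [Li]OC(OCC)=CC(C)=C | intermediate
3 | [(1-ethoxy-3-methylbuta-1,3-dien-1-yl)oxy]trimethylsilane | CCOC(O[Si](C)(C)C)=CC(C)=C | intermediate
4 | acrolein | C=CC=O | starting material
5 | (6S)-6-ethenyl-4-methyl-5,6-dihydro-2H-pyran-2-one | CC1=CC(=O)O[C@H](C=C)C1 | intermediate
6 | (2Z,5S)-5-hydroxy-N-methoxy-N,3-dimethylhepta-2,6-dienamide | CON(C)C(=O)/C=C(/C)C[C@H](O)C=C | intermediate
7 | (2Z,5S)-5-{[tert-butyl(dimethyl)silyl]oxy}-N-methoxy-N,3-dimethylhepta-2,6-dienamide | CON(C)C(=O)/C=C(/C)C[C@H](O[Si](C)(C)C(C)(C)C)C=C | intermediate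
8 | (2Z,5S)-5-{[tert-butyl(dimethyl)silyl]oxy}-3-methylhepta-2,6-dienal | O=C/C=C(/C)C[C@H](O[Si](C)(C)C(C)(C)C)C=C | intermediate
9 | methyl propiolate | C#CC(=O)OC | starting material
10 | methyl 3-(methylzincio)prop-2-ynoate | C[Zn]C#CC(=O)OC | intermediate
11 | methyl (4R,5Z,8S)-8-{[tert-butyl(dimethyl)silyl]oxy}-4-hydroxy-6-methyldeca-5,9-dien-2-ynoate | COC(=O)C#C[C@H](O)/C=C(/C)C[C@H](O[Si](C)(C)C(C)(C)C)C=C | intermediate
12 | formaldehyde (from paraformaldehyde) | C=O | starting material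
13 | methyl (2E,4R,5Z,8S)-8-{[tert-butyl(dimethyl)silyl]oxy}-2-(diisobutylalumanyl)-4-[(diisobutylalumanyl)oxy]-6-methyldeca-2,5,9-trienoate | COC(=O)/C([Al](CC(C)C)CC(C)C)=C\[C@H](O[Al](CC(C)C)CC(C)C)/C=C(/C)C[C@H](O[Si](C)(C)C(C)(C)C)C=C | intermediate
14 | methyl (2Z,4R,5Z,8S)-8-{[tert-butyl(dimethyl)silyl]oxy}-4-hydroxy-2-(hydroxymethyl)-6-methyldeca-2,5,9-trienoate | COC(=O)/C(CO)=C\[C@H](O)/C=C(/C)C[C@H](O[Si](C)(C)C(C)(C)C)C=C | intermediate
15 | (5R)-5-[(1Z,4S)-4-{[tert-butyl(dimethyl)silyl]oxy}-2-methylhexa-1,5-dien-1-yl]-3-(hydroxymethyl)furan-2(5H)-one | OCC1=C[C@@H](/C=C(/C)C[C@H](O[Si](C)(C)C(C)(C)C)C=C)OC1=O | intermediate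
16 | (5R)-3-(bromomethyl)-5-[(1Z,4S)-4-{[tert-butyl(dimethyl)silyl]oxy}-2-methylhexa-1,5-dien-1-yl]furan-2(5H)-one | BrCC1=C[C@@H](/C=C(/C)C[C@H](O[Si](C)(C)C(C)(C)C)C=C)OC1=O | intermediate
17 | 2-bromoprop-2-en-1-ol | OCC(Br)=C | starting material
18 | [(2-bromoprop-2-en-1-yl)oxy](tert-butyl)dimethylsilane | C=C(Br)CO[Si](C)(C)C(C)(C)C | intermediate
19 | ethylene oxide | C1CO1 | starting material
20 | (3-{[tert-butyl(dimethyl)silyl]oxy}prop-1-en-2-yl)lithium | [Li]C(=C)CO[Si](C)(C)C(C)(C)C | intermediate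
21 | 3-({[tert-butyl(dimethyl)silyl]oxy}methyl)but-3-en-1-ol | OCCC(=C)CO[Si](C)(C)C(C)(C)C | intermediate
22 | 3-({[tert-butyl(dimethyl)silyl]oxy}methyl)but-3-enal | O=CCC(=C)CO[Si](C)(C)C(C)(C)C | intermediate
23 | bromo({(5R)-5-[(1Z,4S)-4-{[tert-butyl(dimethyl)silyl]oxy}-2-methylhexa-1,5-dien-1-yl]-2-oxo-2,5-dihydrofuran-3-yl}methyl)zinc | Br[Zn]CC1=C[C@@H](/C=C(/C)C[C@H](O[Si](C)(C)C(C)(C)C)C=C)OC1=O | intermediate
24 | (4R,5R)-4-[(1S)-3-({[tert-butyl(dimethyl)silyl]oxy}methyl)-1-hydroxybut-3-en-1-yl]-5-[(1Z,4S)-4-{[tert-butyl(dimethyl)silyl]oxy}-2-methylhexa-1,5-dien-1-yl]-3-methylideneoxolan-2-one | C=C1C(=O)O[C@H](/C=C(/C)C[C@H](O[Si](C)(C)C(C)(C)C)C=C)[C@H]1[C@@H](O)CC(=C)CO[Si](C)(C)C(C)(C)C | intermediate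
25 | angelic acid [(2Z)-2-methylbut-2-enoic acid] | C/C=C(/C)C(=O)O | starting material
26 | (2Z)-2-methylbut-2-enoic 2,4,6-trichlorobenzoic anhydride | C/C=C(/C)C(=O)OC(=O)c1c(Cl)cc(Cl)cc1Cl | intermediate
27 | (1S)-3-({[tert-butyl(dimethyl)silyl]oxy}methyl)-1-{(2R,3R)-2-[(1Z,4S)-4-{[tert-butyl(dimethyl)silyl]oxy}-2-methylhexa-1,5-dien-1-yl]-4-methylidene-5-oxooxolan-3-yl}but-3-en-1-yl (2Z)-2-methylbut-2-enoate | C=C1C(=O)O[C@H](/C=C(/C)C[C@H](O[Si](C)(C)C(C)(C)C)C=C)[C@H]1[C@@H](OC(=O)/C(C)=C\C)CC(=C)CO[Si](C)(C)C(C)(C)C | intermediate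
28 | (1S)-1-{(2R,3R)-2-[(1Z,4S)-4-hydroxy-2-methylhexa-1,5-dien-1-yl]-4-methylidene-5-oxooxolan-3-yl}-3-(hydroxymethyl)but-3-en-1-yl (2Z)-2-methylbut-2-enoate | C=C1C(=O)O[C@H](/C=C(/C)C[C@H](O)C=C)[C@H]1[C@@H](OC(=O)/C(C)=C\C)CC(=C)CO | intermediate
29 | (3aR,4S,6E,8S,10Z,11aR)-8-hydroxy-6-(hydroxymethyl)-10-methyl-3-methylidene-2-oxo-2,3,3a,4,5,8,9,11a-octahydrocyclodeca[b]furan-4-yl (2Z)-2-methylbut-2-enoate | C=C1C(=O)O[C@@H]2/C=C(/C)C[C@H](O)/C=C(/CO)C[C@H](OC(=O)/C(C)=C\C)[C@@H]12 | target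

**Total step count:** 14. **Longest linear sequence:** 11 steps (1–7, then 11–14); steps 8–10 make the aldehyde branch.

**Three steps most likely to fail**

Step 14 (RCM to a ten-membered ring with a trisubstituted olefin; oligomerisation, no closure, or reaction at the α-methylene lactone). The fallback reverses the order of the two C–C bond formations; it sets out from 16 (with 22) and comes back at 29. Aqueous HF in MeCN removes the silyl group of 16 to give (5R)-3-(bromomethyl)-5-[(1Z,4S)-4-hydroxy-2-methylhexa-1,5-dien-1-yl]furan-2(5H)-one F7. Aldehyde 22 is converted (HC(OMe)3, MeOH, PPTS) into tert-butyl[(4,4-dimethoxy-2-methylidenebutyl)oxy]dimethylsilane F8. F8 is joined to F7 (TESOTf, 2,4,6-collidine) as the mixed methyl acetal (5R)-3-(bromomethyl)-5-[(1Z,4S)-4-{[3-({[tert-butyl(dimethyl)silyl]oxy}methyl)-1-methoxybut-3-en-1-yl]oxy}-2-methylhexa-1,5-dien-1-yl]furan-2(5H)-one F9. RCM is now an easy six-ring closure (Grubbs II, CH2Cl2, 40 °C) that fixes C1=C10 ring-cis in (5R)-3-(bromomethyl)-5-{(1Z)-3-[(2S)-4-({[tert-butyl(dimethyl)silyl]oxy}methyl)-6-methoxy-5,6-dihydro-2H-pyran-2-yl]-2-methylprop-1-en-1-yl}furan-2(5H)-one F10. Mild hydrolysis (PPTS, THF/H2O) gives the lactol (5R)-3-(bromomethyl)-5-{(1Z)-3-[(2S)-4-({[tert-butyl(dimethyl)silyl]oxy}methyl)-6-hydroxy-5,6-dihydro-2H-pyran-2-yl]-2-methylprop-1-en-1-yl}furan-2(5H)-one F11, a masked C8 aldehyde. An intramolecular Zn-Barbier reaction (Zn, THF/aq. NH4Cl, 2 mM) then closes the ten-membered ring at C7–C8 to (3aR,4S,6E,8S,10Z,11aR)-6-({[tert-butyl(dimethyl)silyl]oxy}methyl)-4,8-dihydroxy-10-methyl-3-methylidene-3a,4,5,8,9,11a-hexahydrocyclodeca[b]furan-2(3H)-one F12; the C7/C8 sense under ring constraint would have to be confirmed. The less hindered allylic C2–OH is silylated selectively (TESCl, imidazole, −40 °C) to (3aR,4S,6E,8S,10Z,11aR)-6-({[tert-butyl(dimethyl)silyl]oxy}methyl)-4-hydroxy-10-methyl-3-methylidene-8-[(triethylsilyl)oxy]-3a,4,5,8,9,11a-hexahydrocyclodeca[b]furan-2(3H)-one F13. Acylation with mixed anhydride 26 as in step 12 gives (3aR,4S,6E,8S,10Z,11aR)-6-({[tert-butyl(dimethyl)silyl]oxy}methyl)-10-methyl-3-methylidene-2-oxo-8-[(triethylsilyl)oxy]-2,3,3a,4,5,8,9,11a-octahydrocyclodeca[b]furan-4-yl (2Z)-2-methylbut-2-enoate F14, and HF·pyridine gives 29.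

Step 6 (vinylalumination / formaldehyde trapping; risks are 1,2-reduction, loss of the cis geometry through an allenolate, and poor trapping). The fallback replaces aldehyde trapping by cross-coupling; it sets out from 11 and comes back at 15. Pd(PPh3)4-catalysed syn-hydrostannation (Bu3SnH, THF) puts tin α to the ester and H on C7 cis to it, and the Z-hydroxy ester lactonises to (5R)-5-[(1Z,4S)-4-{[tert-butyl(dimethyl)silyl]oxy}-2-methylhexa-1,5-dien-1-yl]-3-(tributylstannyl)furan-2(5H)-one F5. Iododestannylation (I2, CH2Cl2, 0 °C) gives (5R)-5-[(1Z,4S)-4-{[tert-butyl(dimethyl)silyl]oxy}-2-methylhexa-1,5-dien-1-yl]-3-iodofuran-2(5H)-one F6. Stille hydroxymethylation with (tributylstannyl)methanol (Pd(PPh3)4, dioxane, 80 °C) gives 15.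

Step 2 (catalytic asymmetric vinylogous aldol with volatile, polymerisable acrolein; ee and yield uncertain). The fallback uses an auxiliary-controlled acetate aldol and builds the Z-lactone by intramolecular olefination; it sets out from 4 and comes back at 5. The titanium enolate of commercial (R)-3-acetyl-4-isopropylthiazolidine-2-thione (TiCl4, i-Pr2NEt, CH2Cl2, −78 °C; antipode if the sense is opposite) adds to 4 to give, after removal of the minor diastereomer, (3S)-3-hydroxy-1-[(4R)-4-(propan-2-yl)-2-sulfanylidene-1,3-thiazolidin-3-yl]pent-4-en-1-one F1. MeNH(OMe)·HCl with imidazole displaces the auxiliary to give (3S)-3-hydroxy-N-methoxy-N-methylpent-4-enamide F2. MeMgBr gives (4S)-4-hydroxyhex-5-en-2-one F3. Esterification with (diethoxyphosphoryl)acetic acid (DCC, DMAP) gives (3S)-5-oxohex-1-en-3-yl (diethoxyphosphoryl)acetate F4. Intramolecular Horner–Wadsworth–Emmons reaction (LiCl, DBU, MeCN) closes the ring to 5 with the olefin necessarily cis.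

**Further compounds**
F1 | step 2 | (3S)-3-hydroxy-1-[(4R)-4-(propan-2-yl)-2-sulfanylidene-1,3-thiazolidin-3-yl]pent-4-en-1-one | C=C[C@@H](O)CC(=O)N1[C@H](C(C)C)CSC1=S
F2 | step 2 | (3S)-3-hydroxy-N-methoxy-N-methylpent-4-enamide | C=C[C@@H](O)CC(=O)N(C)OC
F3 | step 2 | (4S)-4-hydroxyhex-5-en-2-one | C=C[C@@H](O)CC(C)=O
F4 | step 2 | (3S)-5-oxohex-1-en-3-yl (diethoxyphosphoryl)acetate | C=C[C@H](CC(C)=O)OC(=O)CP(=O)(OCC)OCC
F5 | step 6 | (5R)-5-[(1Z,4S)-4-{[tert-butyl(dimethyl)silyl]oxy}-2-methylhexa-1,5-dien-1-yl]-3-(tributylstannyl)furan-2(5H)-one | CCCC[Sn](CCCC)(CCCC)C1=C[C@@H](/C=C(/C)C[C@H](O[Si](C)(C)C(C)(C)C)C=C)OC1=O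
F6 | step 6 | (5R)-5-[(1Z,4S)-4-{[tert-butyl(dimethyl)silyl]oxy}-2-methylhexa-1,5-dien-1-yl]-3-iodofuran-2(5H)-one | IC1=C[C@@H](/C=C(/C)C[C@H](O[Si](C)(C)C(C)(C)C)C=C)OC1=O
F7 | step 14 | (5R)-3-(bromomethyl)-5-[(1Z,4S)-4-hydroxy-2-methylhexa-1,5-dien-1-yl]furan-2(5H)-one | BrCC1=C[C@@H](/C=C(/C)C[C@H](O)C=C)OC1=O
F8 | step 14 | tert-butyl[(4,4-dimethoxy-2-methylidenebutyl)oxy]dimethylsilane | COC(OC)CC(=C)CO[Si](C)(C)C(C)(C)C
F9 | step 14 | (5R)-3-(bromomethyl)-5-[(1Z,4S)-4-{[3-({[tert-butyl(dimethyl)silyl]oxy}methyl)-1-methoxybut-3-en-1-yl]oxy}-2-methylhexa-1,5-dien-1-yl]furan-2(5H)-one | BrCC1=C[C@@H](/C=C(/C)C[C@H](OC(OC)CC(=C)CO[Si](C)(C)C(C)(C)C)C=C)OC1=O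
F10 | step 14 | (5R)-3-(bromomethyl)-5-{(1Z)-3-[(2S)-4-({[tert-butyl(dimethyl)silyl]oxy}methyl)-6-methoxy-5,6-dihydro-2H-pyran-2-yl]-2-methylprop-1-en-1-yl}furan-2(5H)-one | BrCC1=C[C@@H](/C=C(/C)C[C@H]2C=C(CO[Si](C)(C)C(C)(C)C)CC(OC)O2)OC1=O
F11 | step 14 | (5R)-3-(bromomethyl)-5-{(1Z)-3-[(2S)-4-({[tert-butyl(dimethyl)silyl]oxy}methyl)-6-hydroxy-5,6-dihydro-2H-pyran-2-yl]-2-methylprop-1-en-1-yl}furan-2(5H)-one | BrCC1=C[C@@H](/C=C(/C)C[C@H]2C=C(CO[Si](C)(C)C(C)(C)C)CC(O)O2)OC1=O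
F12 | step 14 | (3aR,4S,6E,8S,10Z,11aR)-6-({[tert-butyl(dimethyl)silyl]oxy}methyl)-4,8-dihydroxy-10-methyl-3-methylidene-3a,4,5,8,9,11a-hexahydrocyclodeca[b]furan-2(3H)-one | C=C1C(=O)O[C@@H]2/C=C(/C)C[C@H](O)/C=C(/CO[Si](C)(C)C(C)(C)C)C[C@H](O)[C@@H]12
F13 | step 14 | (3aR,4S,6E,8S,10Z,11aR)-6-({[tert-butyl(dimethyl)silyl]oxy}methyl)-4-hydroxy-10-methyl-3-methylidene-8-[(triethylsilyl)oxy]-3a,4,5,8,9,11a-hexahydrocyclodeca[b]furan-2(3H)-one | C=C1C(=O)O[C@@H]2/C=C(/C)C[C@H](O[Si](CC)(CC)CC)/C=C(/CO[Si](C)(C)C(C)(C)C)C[C@H](O)[C@@H]12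
F14 | step 14 | (3aR,4S,6E,8S,10Z,11aR)-6-({[tert-butyl(dimethyl)silyl]oxy}methyl)-10-methyl-3-methylidene-2-oxo-8-[(triethylsilyl)oxy]-2,3,3a,4,5,8,9,11a-octahydrocyclodeca[b]furan-4-yl (2Z)-2-methylbut-2-enoate | C=C1C(=O)O[C@@H]2/C=C(/C)C[C@H](O[Si](CC)(CC)CC)/C=C(/CO[Si](C)(C)C(C)(C)C)C[C@H](OC(=O)/C(C)=C\C)[C@@H]12
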